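**Retrosynthetic overview**

- Target 22 ⇐ desilylation, C=CH2 from the ketone 20, and C–C bond formation between ring aldehyde 12 and the (R)-side-chain Grignard reagent 18 (from (R)-α-hydroxy-γ-butyrolactone).
- Feature used: on the cyclohexane, the oxygen on C1 is cis to Cl on C4 and trans to Br on C3, so O1 can bridge across the ring to C4 on exactly the face that chlorine must finally occupy.
- C4–Cl ⇐ retentive TiCl4 opening of the C4–O7 bond of the 7-oxabicyclo[2.2.1]heptane 9, with the C3 bromine participating ⇐ NBS transannular bromoetherification of cyclohexenol ester 8 (forms C3–Br and C4–O).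
- 8 ⇐ methanolysis of the Diels–Alder adduct 7 of isoprene with the methylidene-dioxolanone 5 derived from (R)-lactic acid (sets C1).
- Ring order: cyclohexene (step 3), temporary oxolane bridge (step 5), bridge cleaved again (step 6).

Key step: step 5

Remark: ring carbons keep one numbering throughout (C1 carbinol carbon, C2 CH2, C3 CHBr, C4 CClMe, C5, C6; O7 is the bridging oxygen of the bicyclic ether), and the thermal Diels–Alder reaction is assumed to favour the usual "para" adduct of a 2-substituted diene.

**Route**

Step 1
Reactants: 1 (R)-lactic acid; 2 pivalaldehyde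
Product: 3 (2R,5R)-2-tert-butyl-5-methyl-1,3-dioxolan-4-one
Conditions: TsOH·H2O (cat.), H2SO4 (cat.), pentane, reflux, Dean–Stark; recrystallisation (Et2O/pentane, −78 °C)
Reagents that add atoms: none
Why: Acid-catalysed acetalisation of an α-hydroxy acid (Seebach dioxolanone), in which the acetal carbon equilibrates to the cis isomer, so the lactic acid centre fixes C2 as R.

Step 2
Reactants: 3 (2R,5R)-2-tert-butyl-5-methyl-1,3-dioxolan-4-one
Product: 5 (2R)-2-tert-butyl-5-methylidene-1,3-dioxolan-4-one, via 5-bromo-dioxolanone 4 (not isolated)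
Conditions: NBS, AIBN (cat.), PhCF3 (or CCl4), reflux; filter; then Et3N, CH2Cl2, 0 °C → rt
Reagents that add atoms: N-bromosuccinimide, O=C1CCC(=O)N1Br (its bromine is present only in intermediate 4)
Why: Radical bromination with NBS at the captodative C5–H followed by E2 loss of HBr toward the methyl group leaves the acetal carbon untouched, so C2 now carries all the stereochemical information.

Step 3
Reactants: 5 (2R)-2-tert-butyl-5-methylidene-1,3-dioxolan-4-one; 6 isoprene
Product: 7 (2R,5S)-2-tert-butyl-8-methyl-1,3-dioxaspiro[4.5]dec-7-en-4-one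
Conditions: isoprene (excess), BHT (cat.), toluene, sealed tube, 90–100 °C
Reagents that add atoms: none
Why: Thermal Diels–Alder reaction of a captodative α-oxyacrylate equivalent, in which the diene should add to the exocyclic alkene on the face anti to the tert-butyl group (spiro carbon, the future C1, becomes S) with the methyl group 1,4 to the spiro carbon; a minor "meta" isomer would be removed by crystallisation here or after step 5, where it cannot close to a bridged ether.

Step 4
Reactants: 7 (2R,5S)-2-tert-butyl-8-methyl-1,3-dioxaspiro[4.5]dec-7-en-4-one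
Product: 8 methyl (1S)-1-hydroxy-4-methylcyclohex-3-ene-1-carboxylate
Conditions: NaOMe (0.2 equiv), MeOH, 0 °C → rt
Reagents that add atoms: methanol, CO
Why: Base-catalysed transesterification opens the acylal-type lactone and the hemiacetal left on O1 collapses to pivalaldehyde, which frees the tertiary α-hydroxy ester without touching C1.

Step 5
Reactants: 8 methyl (1S)-1-hydroxy-4-methylcyclohex-3-ene-1-carboxylate
Product: 9 methyl (1S,3R,4R)-3-bromo-4-methyl-7-oxabicyclo[2.2.1]heptane-1-carboxylate (3-endo-bromo)
Conditions: NBS (1.1 equiv), CH2Cl2, 0 °C → rt, dark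
Reagents that add atoms: N-bromosuccinimide, O=C1CCC(=O)N1Br
Why: NBS transfers Br+ reversibly to both faces of the C3=C4 alkene, and only the bromonium ion on the face opposite the C1 hydroxyl is opened intramolecularly, O1 attacking the tertiary carbon C4 through a boat-like ring while bromine stays on C3 (anti addition). The closest known reaction type is the transannular halo- and selenoetherification of cyclohex-3-en-1-ols to 7-oxabicyclo[2.2.1]heptanes (1,4-cineole-type closure). The one new ring, the oxolane O7–C1–C6–C5–C4, closes in a 5-exo mode with respect to the bromonium ion, since the breaking C4–Br bond lies outside it (counted through C2–C3 the same event is 5-endo). C4 is set by the tether, because O1 can reach it only on its own ring face, and C3 is set by the anti opening, which places bromine trans to the oxygen bridge; both therefore derive from the C1 centre made in step 3. The step needs facial selectivity, Markovnikov regiochemistry and chemoselectivity over capture by the ester carbonyl or by succinimide: the first two are enforced by geometry (attack at C3 would need an oxetane, and the bromonium ion syn to O1 cannot be reached and reverts), the third by the higher nucleophilicity of the hydroxyl compared with a methyl ester, whose capture would also require a slow demethylation.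

Step 6
Reactants: 9 methyl (1S,3R,4R)-3-bromo-4-methyl-7-oxabicyclo[2.2.1]heptane-1-carboxylate
Product: 10 methyl (1S,3R,4R)-3-bromo-4-chloro-1-hydroxy-4-methylcyclohexane-1-carboxylate
Conditions: TiCl4 (1.5 equiv), CH2Cl2, −78 → −30 °C; then H2O
Reagents that add atoms: titanium tetrachloride, Cl[Ti](Cl)(Cl)Cl
Why: Proposed new method: TiCl4 should chelate O7 and the ester carbonyl, the tertiary C4–O7 bond (antiperiplanar to the endo C3–Br) should ionise with bromine participation to a C3/C4 bromonium ion, and chloride from the titanate should open it at C4 on the face the oxygen has just left, giving net retention (Cl cis to O1, trans to Br) while the ester-deactivated C1–O7 bond stays intact and the titanium alkoxide is hydrolysed on work-up; the closest known reaction types are the Lewis-acid cleavage of cineole-type bridged ethers to chloro alcohols and the retentive replacement of oxygen by halide in trans-bromohydrin derivatives through a bromonium ion.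

Step 7
Reactants: 10 methyl (1S,3R,4R)-3-bromo-4-chloro-1-hydroxy-4-methylcyclohexane-1-carboxylate
Product: 11 methyl (1S,3R,4R)-3-bromo-4-chloro-4-methyl-1-[(triethylsilyl)oxy]cyclohexane-1-carboxylate
Conditions: TESOTf, 2,6-lutidine, CH2Cl2, −78 → 0 °C
Reagents that add atoms: triethylsilyl trifluoromethanesulfonate, CC[Si](CC)(CC)OS(=O)(=O)C(F)(F)F
Why: Silyl triflate with a hindered pyridine base is the standard silylation of tertiary alcohols, and the non-nucleophilic base should leave the bromochloride alone.

Step 8
Reactants: 11 methyl (1S,3R,4R)-3-bromo-4-chloro-4-methyl-1-[(triethylsilyl)oxy]cyclohexane-1-carboxylate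
Product: 12 (1S,3R,4R)-3-bromo-4-chloro-4-methyl-1-[(triethylsilyl)oxy]cyclohexane-1-carbaldehyde
Conditions: DIBAL-H (1.1 equiv), CH2Cl2, −78 °C; MeOH, then aq. Rochelle salt
Reagents that add atoms: none
Why: Partial DIBAL reduction of an α-silyloxy ester should stop at the aluminium hemiacetal at −78 °C, which releases the non-enolisable aldehyde only on work-up, and the alkyl halides are inert to the hydride at this temperature.

Step 9
Reactants: 13 (R)-α-hydroxy-γ-butyrolactone [(3R)-3-hydroxyoxolan-2-one]
Product: 14 (3R)-3-[(tert-butyldimethylsilyl)oxy]oxolan-2-one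
Conditions: TBSCl, imidazole, DMF, 0 °C → rt
Reagents that add atoms: tert-butyldimethylsilyl chloride, CC(C)(C)[Si](C)(C)Cl
Why: Imidazole-mediated silylation of a secondary alcohol is too mild to epimerise the α-centre of the lactone.

Step 10
Reactants: 14 (3R)-3-[(tert-butyldimethylsilyl)oxy]oxolan-2-one
Product: 15 (3R)-3-[(tert-butyldimethylsilyl)oxy]-5-hydroxypentan-2-one (in equilibrium with its cyclic hemiketal)
Conditions: MeLi (1.05 equiv), THF, −78 °C; AcOH, −78 °C
Reagents that add atoms: methyllithium, [Li]C
Why: Mono-addition of an organolithium to a γ-lactone, in which the lithium hemiketal alkoxide persists at −78 °C so that the ketone appears only after the quench and a second addition is avoided.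

Step 11
Reactants: 15 (3R)-3-[(tert-butyldimethylsilyl)oxy]-5-hydroxypentan-2-one
Product: 16 (3R)-3-[(tert-butyldimethylsilyl)oxy]-4-methylpent-4-en-1-ol
Conditions: Ph3PCH3Br (3 equiv), n-BuLi (2.8 equiv), THF, 0 °C; then 15, 0 °C → rt
Reagents that add atoms: methyltriphenylphosphonium bromide, C[P+](c1ccccc1)(c1ccccc1)c1ccccc1.[Br-]
Why: Wittig methylenation of the open hydroxy-ketone form, which α-silyloxy methyl ketones undergo faster than enolisation, with the lithium counter-ion and low temperature chosen to hold back O→O silyl migration.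

Step 12
Reactants: 16 (3R)-3-[(tert-butyldimethylsilyl)oxy]-4-methylpent-4-en-1-ol
Product: 17 tert-butyl{[(3R)-5-bromo-2-methylpent-1-en-3-yl]oxy}dimethylsilane
Conditions: CBr4, PPh3, CH2Cl2, 0 °C
Reagents that add atoms: carbon tetrabromide, BrC(Br)(Br)Br
Why: Appel bromination proceeds by SN2 at the primary carbon under neutral conditions and does not involve the stereocentre two bonds away.

Step 13
Reactants: 17 tert-butyl{[(3R)-5-bromo-2-methylpent-1-en-3-yl]oxy}dimethylsilane; 12 (1S,3R,4R)-3-bromo-4-chloro-4-methyl-1-[(triethylsilyl)oxy]cyclohexane-1-carbaldehyde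
Product: 19 (4R)-1-[(1S,3R,4R)-3-bromo-4-chloro-4-methyl-1-[(triethylsilyl)oxy]cyclohexyl]-4-[(tert-butyldimethylsilyl)oxy]-5-methylhex-5-en-1-ol (C1 epimers), via Grignard reagent 18 (not isolated)
Conditions: Mg, I2 (cat.), THF, rt → 40 °C; then 12, THF, −78 → 0 °C; sat. aq. NH4Cl
Reagents that add atoms: magnesium, [Mg] (present only in intermediate 18)
Why: Grignard addition of a primary alkylmagnesium bromide to a non-enolisable aldehyde should be far faster at −78 °C than any attack on the secondary bromide or tertiary chloride, and the new carbinol centre is irrelevant because it is oxidised in the next step.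

Step 14
Reactants: 19 (4R)-1-[(1S,3R,4R)-3-bromo-4-chloro-4-methyl-1-[(triethylsilyl)oxy]cyclohexyl]-4-[(tert-butyldimethylsilyl)oxy]-5-methylhex-5-en-1-ol
Product: 20 (4R)-1-[(1S,3R,4R)-3-bromo-4-chloro-4-methyl-1-[(triethylsilyl)oxy]cyclohexyl]-4-[(tert-butyldimethylsilyl)oxy]-5-methylhex-5-en-1-one
Conditions: Dess–Martin periodinane, NaHCO3, CH2Cl2, 0 °C → rt
Reagents that add atoms: none
Why: Dess–Martin oxidation is neutral when buffered, tolerates silyl ethers, alkenes and alkyl halides, and converges both carbinol epimers on one ketone.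

Step 15
Reactants: 20 (4R)-1-[(1S,3R,4R)-3-bromo-4-chloro-4-methyl-1-[(triethylsilyl)oxy]cyclohexyl]-4-[(tert-butyldimethylsilyl)oxy]-5-methylhex-5-en-1-one
Product: 21 tert-butyl{[(3R)-6-[(1S,3R,4R)-3-bromo-4-chloro-4-methyl-1-[(triethylsilyl)oxy]cyclohexyl]-2-methylhepta-1,6-dien-3-yl]oxy}dimethylsilane
Conditions: Cp2TiMe2 (3 equiv), toluene, 65 °C, dark
Reagents that add atoms: dimethyltitanocene, C[Ti](C)(C1C=CC=C1)C1C=CC=C1 (rings drawn σ-bonded)
Why: Petasis methylenation, in which thermally generated Cp2Ti=CH2 exchanges with hindered ketones by [2+2]/retro-[2+2] and, being neither basic nor reducing, should spare the vicinal bromochloride that a phosphorus ylide (E2) or a zinc-based reagent (reductive elimination) would endanger.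

Step 16
Reactants: 21 tert-butyl{[(3R)-6-[(1S,3R,4R)-3-bromo-4-chloro-4-methyl-1-[(triethylsilyl)oxy]cyclohexyl]-2-methylhepta-1,6-dien-3-yl]oxy}dimethylsilane
Product: 22 (3R)-6-[(1S,3R,4R)-3-bromo-4-chloro-1-hydroxy-4-methylcyclohexyl]-2-methylhepta-1,6-dien-3-ol
Conditions: TBAF (3 equiv), AcOH (3 equiv), THF, 0 °C → rt
Reagents that add atoms: none
Why: Fluoride should cleave both the tertiary triethylsilyl and the secondary allylic TBS ether, and buffering with acetic acid keeps the medium too weakly basic to eliminate HBr or HCl from the bromochloride, which is diequatorial in the preferred chair.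

**Compound list**

1 | (R)-lactic acid | C[C@@H](O)C(=O)O | starting material
2 | pivalaldehyde | CC(C)(C)C=O | starting material
3 | (2R,5R)-2-tert-butyl-5-methyl-1,3-dioxolan-4-one | C[C@H]1O[C@@H](C(C)(C)C)OC1=O | intermediate
4 | (2S,5S)-5-bromo-2-tert-butyl-5-methyl-1,3-dioxolan-4-one (Br expected trans to tert-butyl; acetal carbon unchanged in space, its label changes only through CIP priorities) | C[C@@]1(Br)O[C@@H](C(C)(C)C)OC1=O | intermediate (not isolated)
5 | (2R)-2-tert-butyl-5-methylidene-1,3-dioxolan-4-one | C=C1O[C@@H](C(C)(C)C)OC1=O | intermediate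
6 | isoprene | C=CC(C)=C | starting material
7 | (2R,5S)-2-tert-butyl-8-methyl-1,3-dioxaspiro[4.5]dec-7-en-4-one | O=C1O[C@H](C(C)(C)C)O[C@]12CCC(C)=CC2 | intermediate
8 | methyl (1S)-1-hydroxy-4-methylcyclohex-3-ene-1-carboxylate | COC(=O)[C@]1(O)CCC(C)=CC1 | intermediate
9 | methyl (1S,3R,4R)-3-bromo-4-methyl-7-oxabicyclo[2.2.1]heptane-1-carboxylate | COC(=O)[C@@]12CC[C@@](C)(O1)[C@H](Br)C2 | intermediate
10 | methyl (1S,3R,4R)-3-bromo-4-chloro-1-hydroxy-4-methylcyclohexane-1-carboxylate | COC(=O)[C@]1(O)CC[C@@](C)(Cl)[C@H](Br)C1 | intermediate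
11 | methyl (1S,3R,4R)-3-bromo-4-chloro-4-methyl-1-[(triethylsilyl)oxy]cyclohexane-1-carboxylate | COC(=O)[C@]1(O[Si](CC)(CC)CC)CC[C@@](C)(Cl)[C@H](Br)C1 | intermediate
12 | (1S,3R,4R)-3-bromo-4-chloro-4-methyl-1-[(triethylsilyl)oxy]cyclohexane-1-carbaldehyde | O=C[C@]1(O[Si](CC)(CC)CC)CC[C@@](C)(Cl)[C@H](Br)C1 | intermediate
13 | (R)-α-hydroxy-γ-butyrolactone | O=C1[C@H](O)CCO1 | starting material
14 | (3R)-3-[(tert-butyldimethylsilyl)oxy]oxolan-2-one | O=C1[C@H](O[Si](C)(C)C(C)(C)C)CCO1 | intermediate
15 | (3R)-3-[(tert-butyldimethylsilyl)oxy]-5-hydroxypentan-2-one | CC(=O)[C@H](O[Si](C)(C)C(C)(C)C)CCO | intermediate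
16 | (3R)-3-[(tert-butyldimethylsilyl)oxy]-4-methylpent-4-en-1-ol | C=C(C)[C@H](O[Si](C)(C)C(C)(C)C)CCO | intermediate
17 | tert-butyl{[(3R)-5-bromo-2-methylpent-1-en-3-yl]oxy}dimethylsilane | C=C(C)[C@H](O[Si](C)(C)C(C)(C)C)CCBr | intermediate
18 | {(3R)-3-[(tert-butyldimethylsilyl)oxy]-4-methylpent-4-en-1-yl}magnesium bromide | C=C(C)[C@H](O[Si](C)(C)C(C)(C)C)CC[Mg]Br | intermediate (not isolated)
19 | (4R)-1-[(1S,3R,4R)-3-bromo-4-chloro-4-methyl-1-[(triethylsilyl)oxy]cyclohexyl]-4-[(tert-butyldimethylsilyl)oxy]-5-methylhex-5-en-1-ol (C1 epimers) | C=C(C)[C@H](O[Si](C)(C)C(C)(C)C)CCC(O)[C@]1(O[Si](CC)(CC)CC)CC[C@@](C)(Cl)[C@H](Br)C1 | intermediate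
20 | (4R)-1-[(1S,3R,4R)-3-bromo-4-chloro-4-methyl-1-[(triethylsilyl)oxy]cyclohexyl]-4-[(tert-butyldimethylsilyl)oxy]-5-methylhex-5-en-1-one | C=C(C)[C@H](O[Si](C)(C)C(C)(C)C)CCC(=O)[C@]1(O[Si](CC)(CC)CC)CC[C@@](C)(Cl)[C@H](Br)C1 | intermediate
21 | tert-butyl{[(3R)-6-[(1S,3R,4R)-3-bromo-4-chloro-4-methyl-1-[(triethylsilyl)oxy]cyclohexyl]-2-methylhepta-1,6-dien-3-yl]oxy}dimethylsilane | C=C(C)[C@H](O[Si](C)(C)C(C)(C)C)CCC(=C)[C@]1(O[Si](CC)(CC)CC)CC[C@@](C)(Cl)[C@H](Br)C1 | intermediate
22 | (3R)-6-[(1S,3R,4R)-3-bromo-4-chloro-1-hydroxy-4-methylcyclohexyl]-2-methylhepta-1,6-dien-3-ol | C=C(C)[C@H](O)CCC(=C)[C@]1(O)CC[C@@](C)(Cl)[C@H](Br)C1 | target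

**Step count**

Total: 16 steps. Longest linear sequence: 12 steps (steps 1–8, then 13–16); the side chain (steps 9–12) is made separately.

**Steps most likely to fail**

1. Step 6 (proposed new method). After ionisation of the bridge, the cation may lose a proton (elimination), chloride may attack C3 instead of C4, or bromine may leave as Br+ with reversion to the alkene, so that retentive delivery of chloride to C4 is not the main course. The fallback uses known chemistry and replaces the bridge opening by an undirected interhalogen addition; it sets out from 8. Silylation (TESOTf, 2,6-lutidine, CH2Cl2) should give methyl (1S)-4-methyl-1-[(triethylsilyl)oxy]cyclohex-3-ene-1-carboxylate F1. Tetrabutylammonium dichlorobromate (CH2Cl2, −78 → 0 °C) should then add bromine and chlorine anti and Markovnikov-wise (Cl on C4), giving 11 together with methyl (1S,3S,4S)-3-bromo-4-chloro-4-methyl-1-[(triethylsilyl)oxy]cyclohexane-1-carboxylate F2, to be separated by chromatography. The route is rejoined at 11; the price is the loss of the facial control that the bridge was meant to supply.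

2. Step 5 (key step). Capture of the bromonium ion by the ester carbonyl on the other face (bromolactonisation with demethylation) or by external nucleophiles may outrun the strained transannular closure, and radical allylic bromination may intervene. The fallback changes the electrophile and the way bromine is introduced; it sets out from 8. Intramolecular oxymercuration (Hg(OAc)2, THF, rt; then aq. NaBr) should close the same bridge anti and Markovnikov-wise, giving methyl (1S,3R,4R)-3-(bromomercurio)-4-methyl-7-oxabicyclo[2.2.1]heptane-1-carboxylate F3. Brominolysis of the C–Hg bond with Br2 in pyridine (0 °C, dark) should proceed with retention and return to the route at 9.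

3. Step 15. Exchange between the titanium carbene and the neopentyl-type, α-silyloxy ketone may be slow, so that thermal decay of the reagent and gradual loss of HX from the halogenated ring compete. The fallback is a Peterson olefination, which replaces the carbene exchange by addition of a small carbanion and a separate elimination; it sets out from 20. Me3SiCH2Li with CeCl3 (THF, −78 °C; AcOH quench) should add to the carbonyl to give (5R)-2-[(1S,3R,4R)-3-bromo-4-chloro-4-methyl-1-[(triethylsilyl)oxy]cyclohexyl]-5-[(tert-butyldimethylsilyl)oxy]-6-methyl-1-(trimethylsilyl)hept-6-en-2-ol F4 (C2 epimers). Aqueous HF in MeCN (0 °C → rt) should then effect both the acid-type Peterson elimination and the cleavage of the two silyl ethers, so that the fallback comes back to the route at 22.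

**Further compounds**

F1 | step 6 | methyl (1S)-4-methyl-1-[(triethylsilyl)oxy]cyclohex-3-ene-1-carboxylate | COC(=O)[C@]1(O[Si](CC)(CC)CC)CCC(C)=CC1
F2 | step 6 | methyl (1S,3S,4S)-3-bromo-4-chloro-4-methyl-1-[(triethylsilyl)oxy]cyclohexane-1-carboxylate | COC(=O)[C@]1(O[Si](CC)(CC)CC)CC[C@](C)(Cl)[C@@H](Br)C1
F3 | step 5 | methyl (1S,3R,4R)-3-(bromomercurio)-4-methyl-7-oxabicyclo[2.2.1]heptane-1-carboxylate | COC(=O)[C@@]12CC[C@@](C)(O1)[C@H]([Hg]Br)C2
F4 | step 15 | (5R)-2-[(1S,3R,4R)-3-bromo-4-chloro-4-methyl-1-[(triethylsilyl)oxy]cyclohexyl]-5-[(tert-butyldimethylsilyl)oxy]-6-methyl-1-(trimethylsilyl)hept-6-en-2-ol | C=C(C)[C@H](O[Si](C)(C)C(C)(C)C)CCC(O)(C[Si](C)(C)C)[C@]1(O[Si](CC)(CC)CC)CC[C@@](C)(Cl)[C@H](Br)C1
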